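Remark on the chemistry: the target is the cis, meso (1R,2S) isomer, so every chiral intermediate is carried as a racemate. "Bithienyl" below always means 2,2'-bithiophen-5-yl.

## Analysis of the target

Isocardopatine 17 has a single ring, a cyclobutane, whose adjacent carbons C1 and C2 each carry a (2,2'-bithiophen-5-yl)ethynyl arm, while C3 and C4 are plain CH2 groups. The two stereocentres are cis, so the molecule has a mirror plane and only relative configuration has to be controlled. Both stereocentres are propargylic and the cis isomer is the less stable one, so any step that makes C1–H or C2–H acidic can leak material into the trans series. The bithiophenes are electron-rich: they limit the choice of oxidants and electrophiles, exclude desulfurising metals, and have a free 5'-position that lithium bases can metalate. A cis-1,2-dialkynylcyclobutane is also set up for [3,3] shifts when heated. The difficulty is therefore to make a cis-1,2-disubstituted four-membered ring with no other functionality on it, and to install two aryl alkynes without epimerising next to them. The strategy rests on the six-carbon path Cβ–Cα–C1–C2–Cα'–Cβ', in which Cα is the ring-bound sp carbon and Cβ the thienyl-bound sp carbon. Closed through Cβ–Cβ', this path is a cyclohexene fused to the cyclobutane, that is, the Diels–Alder adduct of a C1=C2 cyclobutene double bond and a 2,3-diarylbutadiene, and its cis ring fusion becomes the cis arms.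

## Retrosynthetic reasoning

**17 to 14, through 16.** Each C≡C of 17 is traced back to a CH2–C(=O)–bithienyl unit of diketone 14, with bis(enol triflate) 16 between them. No carbon–carbon bond is cut. The gain is that 14 is exactly what cleavage of a diaryl alkene delivers, and that in 14 the ring CH groups are beta to the carbonyls, so they cannot epimerise. In 16 the triflate-bearing carbon carries only the aryl group besides the leaving group, so elimination can only give the alkyne and never an allene. The forward reactions must enolise both ketones before one enolate attacks the other carbonyl, and must eliminate without deprotonating the propargylic ring C–H.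

**14 to 12, through 13.** The two carbonyl carbons of 14 are joined to a tetrasubstituted C=C, which turns the open chain into the cis-fused bicyclo[4.2.0]oct-3-ene 12. This is the only place where the six-carbon path can be closed without touching C1 or C2. The forward direction has to cleave an electron-rich alkene flanked by four thiophene rings. Osmium-catalysed syn-dihydroxylation to diol 13 followed by glycol cleavage is chosen because it avoids ozonolysis and avoids an acid-mediated epoxide opening, in which a thienyl-stabilised cation could rearrange. The epoxide variant is kept as the reserve.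

**12 to 10.** Hydrocarbon 12 is traced to ketone 10, which carries a carbonyl at C7 of the bicycle. The carbonyl serves only to turn the four-membered alkene of 4 into a dienophile, and it is removed again by Wolff–Kishner reduction through hydrazone 11. The price is one step. The gain is a cycloaddition that should run near room temperature.

**10 to 4 and 9.** The C1–C2 and C5–C6 bonds of bicycle 10 are cut in a retro-[4+2]. These are the C1–Cα and C2–Cα' bonds of 17. Cutting here places both stereocentres on dienophile 4, where a suprafacial addition to a ring double bond can only give the cis fusion. Diene 9 is symmetric, so there is no regiochemistry to control, and its termini are CH2 groups, so endo and exo approach give the same product.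

**9 to 6 and 7, through 8.** Both aryl–carbon bonds of 9 are cut. The but-2-yne-1,4-diyl unit of dicarbonate 6 becomes the 2,3-disubstituted diene by two successive SN2' arylations under zerovalent palladium catalysis, with allene 8 as the halfway stage. This uses boronate 7 as bought and builds the diene in one operation.

**6 to 5.** Dicarbonate 6 comes from diol 5 by acylation of both hydroxyls.

**4 to 1, through 3 and 2.** The enone double bond of 4 is made by dehydrobromination of beta-bromo ketone 3. This comes from acid 1 by bromodecarboxylation through acyl hypobromite 2.

## Alternatives that were turned down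

**Alternative 1: Wolff ring contraction with an internal lactone trap.**
- Disconnection: the C1–C4 bond of the cyclobutane, which is traced to a five-membered diazo ketone that contracts.
- Key step: irradiation of rac-2-diazo-3-(hydroxymethyl)cyclopentan-1-one A1 should make the ring CH2 on the carbonyl migrate to the diazo carbon, and the hydroxyl should capture the resulting ketene carbon to give rac-cis-3-oxabicyclo[3.2.0]heptan-2-one A2.
- For it: lactone A2 can only be cis-fused, so the relative configuration is secure at that stage. The Wolff rearrangement is dependable. The bithiophenes would enter only at the very end by Sonogashira arylation, so they never meet an oxidant. On that last point it is stronger than the chosen route.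
- Against it: A2 has to be opened to two one-carbon handles, and cis-cyclobutane-1,2-dicarbaldehyde A3 or any equivalent has both stereocentres alpha to a carbonyl just when a basic Seyferth–Gilbert-type homologation is required. The configuration of A3 is therefore at risk in the open-chain stage. A1 itself needs the diazo group on the more hindered alpha carbon, which costs several steps. The whole sequence should run to eleven or twelve steps.
- Comparison: the chosen route keeps the ring CH groups beta to the carbonyls after ring cleavage, and makes both arms at once with the aryl groups already in place.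

**Alternative 2: sulfone carbanion [3+1] double alkylation.**
- Disconnection: both ring bonds to C4, so that C4 arrives as the carbanion carbon of methyl phenyl sulfone A4.
- Key step: twice-deprotonated A4 should displace first the primary and then the secondary propargylic mesylate of rac-1,2-bis[(2,2'-bithiophen-5-yl)ethynyl]propane-1,3-diyl dimethanesulfonate A5. This should close rac-cis-2,3-bis[(2,2'-bithiophen-5-yl)ethynyl]cyclobutyl phenyl sulfone A6, and reductive desulfonylation of A6 would finish.
- For it: it is convergent, the aryl alkynes are present from the start, and on paper it is the shortest endgame. On step economy it is stronger than the chosen route, and it also has no oxidative step.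
- Against it: the cis relationship depends on clean inversion at a secondary propargylic mesylate in one pure diastereomer of A5, which needs its own stereocontrolled synthesis. That centre is flanked by a doubly activated C–H, so the basic sulfonyl carbanion should cause E2 to a conjugated enediyne. The bithienyl-stabilised propargylic cation invites ionisation and SN2' escape. A 4-exo-tet closure is slow in any case. Reductive removal of the sulfone from A6 would also compete with reduction of the aryl alkynes.
- Comparison: the chosen route draws the cis geometry from a pericyclic rule and not from an SN2 reaction at a labile centre, at the cost of more steps.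

**Alternative 3: alkynyl conjugate addition and alkylation onto a bromopropylidene malonate.**
- Disconnection: the C2–Cα bond and the C1–C4 bond.
- Key step: dimethyl 2-(3-bromopropylidene)malonate A7 should take up, at its beta carbon, the Et2Al acetylide made from 5-ethynyl-2,2'-bithiophene A8. The malonate enolate should then displace bromide and give rac-dimethyl 2-[(2,2'-bithiophen-5-yl)ethynyl]cyclobutane-1,1-dicarboxylate A9.
- For it: Michael-initiated ring closure to cyclobutane-1,1-diesters is sound, the materials are cheap, and one complete arm is installed in the ring-forming step. There is no mercury and no oxidative cleavage, and in these respects it is stronger.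
- Against it: in A9 the carbon C1 is a quaternary gem-diester with no stereochemical information. The second arm needs Krapcho dealkoxycarbonylation, reduction, homologation and a Sonogashira arylation, and C1 is alpha to a carbonyl throughout. Since cis is the contra-thermodynamic isomer, this sequence should drift to the trans compound and not to 17. With the preparation of A7 and A8 it is no shorter than the chosen route.
- Comparison: the chosen route spends steps on scaffolding (the C7 carbonyl and the cyclohexene) but sets both centres together and never exposes them to epimerisation.

Key step: step 5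

## Route

**Step 1**
Reactants: 1 3-oxocyclobutane-1-carboxylic acid
Product: 3 3-bromocyclobutan-1-one, via acyl hypobromite 2 (not isolated)
Conditions: HgO (red), Br2, MgSO4, CH2Cl2, reflux, dark
Reagents that add atoms: bromine, BrBr
Why: Hunsdiecker-type bromodecarboxylation in its HgO/Br2 (Cristol–Firth) form; the acyl hypobromite 2 should lose CO2 to a cyclobutyl radical that takes up bromine, and the ketone is inert to these conditions; no stereocentre is formed.

**Step 2**
Reactants: 3 3-bromocyclobutan-1-one
Product: 4 cyclobut-2-en-1-one
Conditions: n-Bu3N (1.1 equiv), neat, rt; vacuum transfer into a −78 °C trap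
Reagents that add atoms: none
Why: E1cB loss of HBr from a beta-bromo ketone with a high-boiling amine; the volatile enone should distil away from the ammonium salt and is kept cold in solution and used at once because it polymerises.

**Step 3**
Reactants: 5 but-2-yne-1,4-diol
Product: 6 but-2-yne-1,4-diyl dimethyl dicarbonate
Conditions: ClCO2Me (2.4 equiv), pyridine, CH2Cl2, 0 °C → rt
Reagents that add atoms: methyl chloroformate, COC(=O)Cl
Why: Plain O-acylation of two primary propargylic alcohols; the methyl carbonate is the leaving group that releases its own methoxide base on ionisation in step 4.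

**Step 4**
Reactants: 6 but-2-yne-1,4-diyl dimethyl dicarbonate; 7 2-(2,2'-bithiophen-5-yl)-4,4,5,5-tetramethyl-1,3,2-dioxaborolane
Product: 9 2,3-bis(2,2'-bithiophen-5-yl)buta-1,3-diene, via allenyl carbonate 8 (not isolated)
Conditions: Pd(PPh3)4 (5 mol %), 7 (2.4 equiv), THF, 65 °C
Reagents that add atoms: none
Why: Tsuji-type propargylic substitution combined with Suzuki–Miyaura coupling under neutral conditions: zerovalent palladium ionises the propargylic carbonate in SN2' fashion to an allenylpalladium methoxide, the methoxide activates the boronate for transmetalation, and reductive elimination gives allene 8. The remaining carbonate of 8 is allylic to the allene and ionises SN2' again to a buta-1,3-dien-2-ylpalladium species, which couples to 9.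

**Step 5 (key step)**
Reactants: 4 cyclobut-2-en-1-one; 9 2,3-bis(2,2'-bithiophen-5-yl)buta-1,3-diene
Product: 10 rac-cis-3,4-bis(2,2'-bithiophen-5-yl)bicyclo[4.2.0]oct-3-en-7-one
Conditions: 4 (2.5 equiv, in portions), ZnCl2 (0.5 equiv, 1 M in Et2O), CH2Cl2, 0 °C → rt
Reagents that add atoms: none
Why: A concerted, asynchronous, suprafacial [4+2] cycloaddition of normal electron demand: the diene HOMO is raised by the two thienyl donors, and the LUMO of 4 is lowered by the carbonyl, by ZnCl2 bound to it, and by the relief of angle strain as the two alkene carbons of the four-membered ring rehybridise towards sp3. The closest known reaction type is the Diels–Alder reaction of cyclobut-2-en-1-one with acyclic 2- and 2,3-substituted buta-1,3-dienes. The one ring closed is the cyclohexene, through a six-membered pericyclic transition state in which both new sigma bonds (C1–C2 and C5–C6 of the bicycle) are made to the same face of the enone. The two new stereocentres C1 and C6 are therefore cis, controlled by the suprafacial geometry of a dienophile whose double bond is locked in a ring; endo or exo approach makes no difference because both diene termini are CH2 groups. Diene 9 is symmetric, so no regiochemical question arises. The selectivity needed is cycloaddition over self-reaction of 4 and over any reaction at the thiophenes; portionwise addition keeps 4 dilute, the diene termini are unhindered, and the thiophene rings are aromatic and do not act as dienes here. C6–H is alpha to the ketone in 10, but the cis fusion is also the stable one for a bicyclo[4.2.0]octan-7-one, so enolisation cannot invert it.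

**Step 6**
Reactants: 10 rac-cis-3,4-bis(2,2'-bithiophen-5-yl)bicyclo[4.2.0]oct-3-en-7-one
Product: 12 cis-3,4-bis(2,2'-bithiophen-5-yl)bicyclo[4.2.0]oct-3-ene, via hydrazone 11 (not isolated)
Conditions: N2H4·H2O, diethylene glycol, 120 °C; then KOH, 195 °C with removal of water
Reagents that add atoms: none
Why: Wolff–Kishner reduction in the Huang-Minlon form, a standard way to deoxygenate ring-fused cyclobutanones; forming hydrazone 11 before the base is added should protect the strained ketone from hydroxide. The ring-fusion centres are not involved, and the thiophenes and the fully substituted, conjugated alkene should tolerate base.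

**Step 7**
Reactants: 12 cis-3,4-bis(2,2'-bithiophen-5-yl)bicyclo[4.2.0]oct-3-ene
Product: 13 cis-fused 3,4-bis(2,2'-bithiophen-5-yl)bicyclo[4.2.0]octane-3,4-diol with the two hydroxyls cis to each other and on the face of the ring-fusion hydrogens
Conditions: OsO4 (10 mol %), NMO (3 equiv), MeSO2NH2 (1 equiv), acetone–t-BuOH–H2O, 40 °C
Reagents that add atoms: osmium tetroxide, O=[Os](=O)(=O)=O; N-methylmorpholine N-oxide, C[N+]1([O-])CCOCC1; water, O
Why: Upjohn syn-dihydroxylation through a cyclic osmate ester, which can only give the cis-diol; attack is expected on the convex face, away from the cyclobutane. Both carbinol centres are destroyed in step 8, so the facial outcome does not matter, and aromatic thiophenes are not osmylated, nor is their sulfur oxidised by NMO.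

**Step 8**
Reactants: 13 the cis-diol of step 7
Product: 14 2,2'-(cis-cyclobutane-1,2-diyl)bis[1-(2,2'-bithiophen-5-yl)ethan-1-one]
Conditions: Pb(OAc)4 (1.1 equiv), CH2Cl2, 0 °C
Reagents that add atoms: none
Why: Criegee glycol cleavage through a cyclic lead diester, fast for a cis-diol even when both carbinols are tertiary. It opens the six-membered ring to two aryl ketones and leaves the cis ring centres beta to the carbonyls, where they cannot epimerise.

**Step 9**
Reactants: 14 2,2'-(cis-cyclobutane-1,2-diyl)bis[1-(2,2'-bithiophen-5-yl)ethan-1-one]
Product: 16 cis-cyclobutane-1,2-diylbis[(1Z)-1-(2,2'-bithiophen-5-yl)ethene-2,1-diyl] bis(trifluoromethanesulfonate), via dipotassium bis-enolate 15 (not isolated)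
Conditions: KN(SiMe3)2 (2.6 equiv), THF, −78 °C, 14 added slowly to the base; PhNTf2 (2.6 equiv), −78 → 0 °C; filtration through basic alumina
Reagents that add atoms: N-phenylbis(trifluoromethanesulfonimide), O=S(=O)(N(c1ccccc1)S(=O)(=O)C(F)(F)F)C(F)(F)F
Why: Double enolate O-triflation; aryl alkyl ketones enolise to the Z(O)-enolates, and inverse addition into excess base should convert each molecule to bis-enolate 15 before a mono-enolate can attack the other carbonyl. The silylamide is too weak to metalate thiophene, and the ring centres are allylic but not acidic under these conditions.

**Step 10**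
Reactants: 16 the bis(enol triflate) of step 9
Product: 17 isocardopatine, cis-1,2-bis[(2,2'-bithiophen-5-yl)ethynyl]cyclobutane
Conditions: LiN(iPr)2 (2.4 equiv), THF, −78 °C, 20 min; aq. NH4Cl at −78 °C
Reagents that add atoms: none
Why: Double E2 elimination of the vinyl triflates, with the vinyl hydrogen anti to the leaving group in the Z isomers; since the triflate-bearing carbon carries only the aryl group, only the alkyne can form. Low temperature, a small excess of base and a cold quench are meant to keep the propargylic ring C–H untouched, so the cis configuration set in step 5 is carried through.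

## Compound list

1 | 3-oxocyclobutane-1-carboxylic acid | O=C1CC(C1)C(=O)O | starting material
2 | 3-oxocyclobutane-1-carbonyl hypobromite | O=C1CC(C1)C(=O)OBr | intermediate
3 | 3-bromocyclobutan-1-one | O=C1CC(Br)C1 | intermediate
4 | cyclobut-2-en-1-one | O=C1C=CC1 | intermediate
5 | but-2-yne-1,4-diol | OCC#CCO | starting material
6 | but-2-yne-1,4-diyl dimethyl dicarbonate | COC(=O)OCC#CCOC(=O)OC | intermediate
7 | 2-(2,2'-bithiophen-5-yl)-4,4,5,5-tetramethyl-1,3,2-dioxaborolane | CC1(C)OB(OC1(C)C)c1ccc(-c2cccs2)s1 | starting material
8 | 2-(2,2'-bithiophen-5-yl)buta-2,3-dien-1-yl methyl carbonate | C=C=C(COC(=O)OC)c1ccc(-c2cccs2)s1 | intermediate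
9 | 2,3-bis(2,2'-bithiophen-5-yl)buta-1,3-diene | C=C(c1ccc(-c2cccs2)s1)C(=C)c1ccc(-c2cccs2)s1 | intermediate
10 | rac-cis-3,4-bis(2,2'-bithiophen-5-yl)bicyclo[4.2.0]oct-3-en-7-one (ring-fusion hydrogens cis) | O=C1C[C@H]2CC(c3ccc(-c4cccs4)s3)=C(c3ccc(-c4cccs4)s3)C[C@@H]12 | intermediate
11 | (E)-hydrazone of 10, [rac-cis-3,4-bis(2,2'-bithiophen-5-yl)bicyclo[4.2.0]oct-3-en-7-ylidene]hydrazine | N/N=C1\C[C@H]2CC(c3ccc(-c4cccs4)s3)=C(c3ccc(-c4cccs4)s3)C[C@@H]12 | intermediate
12 | cis-3,4-bis(2,2'-bithiophen-5-yl)bicyclo[4.2.0]oct-3-ene (meso) | C1C[C@H]2CC(c3ccc(-c4cccs4)s3)=C(c3ccc(-c4cccs4)s3)C[C@@H]12 | intermediate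
13 | cis-fused 3,4-bis(2,2'-bithiophen-5-yl)bicyclo[4.2.0]octane-3,4-diol, hydroxyls cis to each other and to the ring-fusion hydrogens (meso) | C1C[C@H]2C[C@@](O)(c3ccc(-c4cccs4)s3)[C@@](O)(c3ccc(-c4cccs4)s3)C[C@@H]12 | intermediate
14 | 2,2'-(cis-cyclobutane-1,2-diyl)bis[1-(2,2'-bithiophen-5-yl)ethan-1-one] (meso) | O=C(C[C@@H]1CC[C@@H]1CC(=O)c1ccc(-c2cccs2)s1)c1ccc(-c2cccs2)s1 | intermediate
15 | dipotassium (Z,Z)-bis-enolate of 14 | [K+].[K+].[O-]/C(=C\[C@@H]1CC[C@@H]1/C=C(\[O-])c1ccc(-c2cccs2)s1)c1ccc(-c2cccs2)s1 | intermediate
16 | cis-cyclobutane-1,2-diylbis[(1Z)-1-(2,2'-bithiophen-5-yl)ethene-2,1-diyl] bis(trifluoromethanesulfonate) | O=S(=O)(O/C(=C\[C@@H]1CC[C@@H]1/C=C(\OS(=O)(=O)C(F)(F)F)c1ccc(-c2cccs2)s1)c1ccc(-c2cccs2)s1)C(F)(F)F | intermediate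
17 | isocardopatine, (1R,2S)-1,2-bis[(2,2'-bithiophen-5-yl)ethynyl]cyclobutane (cis, meso) | C(#C[C@@H]1CC[C@@H]1C#Cc1ccc(-c2cccs2)s1)c1ccc(-c2cccs2)s1 | target

## Step count and risk

Total: 10 steps. Longest linear sequence: 8 steps (steps 1, 2, 5, 6, 7, 8, 9, 10; the diene branch through steps 3 and 4 is equally long).

**Step 5 (key step).** The strained enone may dimerise or oligomerise faster than it is intercepted, because the 2,3-diaryl diene has to reach a crowded s-cis conformer. The ZnCl2 may also degrade the electron-rich diene. The fallback sets out from 4 and raises the reactivity of the dienophile in place of Lewis acid activation. Bromine addition to 4 in CH2Cl2 at −78 °C would give rac-trans-2,3-dibromocyclobutan-1-one F1, and Et3N would eliminate HBr to 2-bromocyclobut-2-en-1-one F2. Thermal cycloaddition of F2 with 9 would give rac-cis-6-bromo-3,4-bis(2,2'-bithiophen-5-yl)bicyclo[4.2.0]oct-3-en-7-one F3. Radical debromination of F3 (Bu3SnH, AIBN, benzene, 80 °C) would return to the route at 10, since hydrogen transfer to the ring-fusion radical should give the far less strained cis fusion.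

**Step 4.** Protodeboronation of the 2-thienyl boronate, or stalling of the cascade after the first arylation under base-free conditions, would cut the supply of diene. The fallback sets out from 5 and uses a hard nucleophile with copper in place of boron and palladium. O-Methylation of 5 (NaH, MeI, THF) would give 1,4-dimethoxybut-2-yne F4. Treatment of F4 with (2,2'-bithiophen-5-yl)magnesium bromide F5 (from commercial 5-bromo-2,2'-bithiophene and Mg in THF) and catalytic CuBr would bring in both aryl groups by two successive SN2' displacements of methoxide, returning at 9.

**Step 6.** At 195 °C in KOH the double bond may migrate out of the diaryl-substituted position through a thienyl-stabilised allyl anion, or hydroxide may open the four-membered ketone before the hydrazone is complete. The fallback sets out from 10 and replaces the hot-base step by a hydride reduction. Condensation of 10 with TsNHNH2 in EtOH would give the corresponding (E)-4-methylbenzenesulfonylhydrazone F6. Reduction of F6 with catecholborane in CHCl3 at 0 °C followed by NaOAc·3H2O at reflux would release sulfinate and N2 and return at 12.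

**Step 7.** Osmylation of a twisted, tetrasubstituted diaryl alkene is slow, as is hydrolysis of its osmate ester, which gives time for oxidation at the bithiophenes. The fallback sets out from 12 and uses electrophilic oxygen transfer. Dimethyldioxirane in acetone at −20 °C would give the convex-face epoxide 3,4-bis(2,2'-bithiophen-5-yl)-3,4-epoxy-cis-bicyclo[4.2.0]octane F7. H5IO6 in THF–H2O at 0 °C would open F7 to the diol and cleave that in the same flask, returning at 14. Its own risk is a semipinacol shift of the thienyl-stabilised cation, which is why it is the reserve.

**Step 9.** A mono-enolate may close a five-membered ring by aldol attack on the second ketone before the second deprotonation, and the electron-rich enol triflates may hydrolyse on silica. The fallback sets out from 14 and reverses the polarity of the activation. Tf2O with 2,6-di-tert-butyl-4-methylpyridine in CH2Cl2 (−78 → 0 °C) would triflate each carbonyl oxygen first and then remove the alpha proton, so no enolate is present. It returns at 16; either alkene geometry is acceptable because only the alkyne can form in step 10.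

**Step 10.** Excess amide base may deprotonate the propargylic ring C–H, and reprotonation would then drain material into the trans isomer. It may also metalate the thiophene 5'-position or attack sulfur of the triflate and return the ketone. The fallback sets out from 14 and avoids metal amides altogether by a Barton vinyl iodide sequence. N2H4·H2O in EtOH at reflux would give the (E,E)-bis-hydrazone F8. Iodine with 1,1,3,3-tetramethylguanidine in THF at 0 °C would convert F8 to the bis(vinyl iodide) cis-cyclobutane-1,2-diylbis[(1Z)-1-(2,2'-bithiophen-5-yl)-1-iodoethene-2,1-diyl] F9. t-BuOK in THF at 0 °C, a base too weak to metalate thiophene, would then eliminate HI from both arms of F9 and return at 17.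

## Further compounds

F1 | step 5 | rac-trans-2,3-dibromocyclobutan-1-one | O=C1C[C@H](Br)[C@H]1Br
F2 | step 5 | 2-bromocyclobut-2-en-1-one | O=C1CC=C1Br
F3 | step 5 | rac-cis-6-bromo-3,4-bis(2,2'-bithiophen-5-yl)bicyclo[4.2.0]oct-3-en-7-one | O=C1C[C@H]2CC(c3ccc(-c4cccs4)s3)=C(c3ccc(-c4cccs4)s3)C[C@@]12Br
F4 | step 4 | 1,4-dimethoxybut-2-yne | COCC#CCOC
F5 | step 4 | (2,2'-bithiophen-5-yl)magnesium bromide | Br[Mg]c1ccc(-c2cccs2)s1
F6 | step 6 | (E)-4-methylbenzenesulfonylhydrazone of 10 | Cc1ccc(cc1)S(=O)(=O)N/N=C1\C[C@H]2CC(c3ccc(-c4cccs4)s3)=C(c3ccc(-c4cccs4)s3)C[C@@H]12
F7 | step 7 | 3,4-bis(2,2'-bithiophen-5-yl)-3,4-epoxy-cis-bicyclo[4.2.0]octane, epoxide oxygen on the face of the ring-fusion hydrogens | C1C[C@H]2C[C@]3(c4ccc(-c5cccs5)s4)O[C@]3(c3ccc(-c4cccs4)s3)C[C@@H]12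
F0 | step 9 | none | none
F8 | step 10 | (E,E)-bis-hydrazone of 14 | N/N=C(\C[C@@H]1CC[C@@H]1C/C(=N\N)c1ccc(-c2cccs2)s1)c1ccc(-c2cccs2)s1
F9 | step 10 | cis-cyclobutane-1,2-diylbis[(1Z)-1-(2,2'-bithiophen-5-yl)-1-iodoethene-2,1-diyl] | I/C(=C\[C@@H]1CC[C@@H]1/C=C(\I)c1ccc(-c2cccs2)s1)c1ccc(-c2cccs2)s1
A1 | alternative 1 | rac-2-diazo-3-(hydroxymethyl)cyclopentan-1-one | [N-]=[N+]=C1[C@@H](CO)CCC1=O
A2 | alternative 1 | rac-cis-3-oxabicyclo[3.2.0]heptan-2-one | O=C1OC[C@@H]2CC[C@H]12
A3 | alternative 1 | cis-cyclobutane-1,2-dicarbaldehyde | O=C[C@@H]1CC[C@@H]1C=O
A4 | alternative 2 | methyl phenyl sulfone | CS(=O)(=O)c1ccccc1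
A5 | alternative 2 | rac-1,2-bis[(2,2'-bithiophen-5-yl)ethynyl]propane-1,3-diyl dimethanesulfonate, the diastereomer that gives the cis ring on inversion | CS(=O)(=O)OC[C@@H](C#Cc1ccc(-c2cccs2)s1)[C@@H](OS(C)(=O)=O)C#Cc1ccc(-c2cccs2)s1
A6 | alternative 2 | rac-cis-2,3-bis[(2,2'-bithiophen-5-yl)ethynyl]cyclobutyl phenyl sulfone | O=S(=O)(c1ccccc1)[C@@H]1C[C@@H](C#Cc2ccc(-c3cccs3)s2)[C@H]1C#Cc1ccc(-c2cccs2)s1
A7 | alternative 3 | dimethyl 2-(3-bromopropylidene)malonate | COC(=O)C(=CCCBr)C(=O)OC
A8 | alternative 3 | 5-ethynyl-2,2'-bithiophene | C#Cc1ccc(-c2cccs2)s1
A9 | alternative 3 | rac-dimethyl 2-[(2,2'-bithiophen-5-yl)ethynyl]cyclobutane-1,1-dicarboxylate | COC(=O)C1(C(=O)OC)CC[C@H]1C#Cc1ccc(-c2cccs2)s1
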